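Sunday's flask was to get 0.200 M of starting material, the limiting reagent, and twice that of partner. I had to decide whether to keep that charge and leave it for 34 min.

| flask | starting material | partner | free catalyst | time |
|---|---|---|---|---|
| Tuesday's | 0.400 M | 1.20 M | 0.0120 M |  |
| Friday's | 0.400 M | 1.20 M | 0.0180 M |  |
| Monday's | 0.400 M | 2.40 M | 0.0120 M |  |
| Thursday's | 0.800 M | 1.20 M | 0.0120 M |  |
| Sunday's | 0.200 M | 0.400 M | 0.0120 M | 34 min |

| run | time / min | [product] / M |
|---|---|---|
| Tuesday's run | 2.6 | 0.0459 |
| Tuesday's run | 7.8 | 0.1144 |
| Tuesday's run | 15 | 0.1795 |
| Tuesday's run | 24 | 0.2279 |
| Tuesday's run | 34 | 0.2569 |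
| Friday's run | 2.6 | 0.0548 |
| Friday's run | 7.8 | 0.1379 |
| Friday's run | 15 | 0.2111 |
| Friday's run | 24 | 0.2568 |
| Friday's run | 34 | 0.2808 |
| Monday's run | 2.6 | 0.0876 |
| Monday's run | 7.8 | 0.2032 |
| Monday's run | 15 | 0.2885 |
| Monday's run | 24 | 0.3205 |
| Monday's run | 34 | 0.3292 |
| Thursday's run | 2.6 | 0.0690 |
| Thursday's run | 7.8 | 0.1765 |
| Thursday's run | 15 | 0.2766 |
| Thursday's run | 24 | 0.3558 |
| Thursday's run | 34 | 0.4047 |

(each reading ± 0.001 M)

- Overall: starting material + partner -> product, with free catalyst as catalyst.
- Constant volume, constant temperature.
- Bound and free are read together.
- "The second partner" is partner.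
- An order is taken over about fifteen percent of the charge, up and down.

- order of the initial rate in [partner], near the charge of the Tuesday's run, the rate being that where two percent of its starting material are product
- order of the initial rate in [starting material], near the charge of the Tuesday's run, the rate being that where two percent of its starting material are product (one fixed amount of product, the same in the runs compared)
- product in the Sunday's run at 34 min, as a share of the starting material charged

1. I took each run's first reading over its time as its opening rate. Tuesday's run gave 0.0177 M min⁻¹.

2. Monday's and Thursday's first readings, set against Tuesday's, gave me orders of 0.932 in partner and 0.588 in starting material. These are readings over a doubling, wider than the span asked.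

3. Those orders carried Tuesday's rate to Sunday's charge, which gave 0.00422 M min⁻¹.

4. For the early end I used the opening share, which came to 0.717 for Sunday's flask: the opening rate times the time, over the starting material charged. Early on, the product share follows it.

5. For the late end I used the bend in the curves. Tuesday's run stood at 64.2 % at 34 min, and Thursday's at 50.6 %, both with Sunday's catalyst charge. I took these as rough ceilings, though both runs were still rising at that reading. Sunday's ratio of partner to starting material lies below Tuesday's and above Thursday's, so on a log scale I placed its ceiling at 56.2 %.

6. I joined the ends: share = ceiling × (1 − exp(−opening share/ceiling)). For Sunday this gave 40.5 %.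

7. I tested the join on Tuesday's run at 15 min. It gave 41.3 % against a reading of 44.9 %, so it ran lower than the reading there.

8. Sunday's opening share was larger than its ceiling, so I expected Sunday's flask to be well into its bend by 34 min. I kept the charge and the time.

The forecast gave 0.98, 0.65 and 35 %, saying “That points to a reversible reaction”; its orders stand above mine and its share below mine.

Sunday's flask gave 37.7 % at 34 min, which is 2.8 percentage points under my share, and the orders near Tuesday's charge came to 1.0 and 0.65.

    2 free catalyst ⇌ catalyst dimer, settled at all times (721.0 M⁻¹)
    free catalyst + starting material + partner → product + free catalyst (36.30 M⁻² min⁻¹)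
    2 starting material ⇌ idle substrate dimer, settled at all times (4.030 M⁻¹)
    2 starting material → homo dimer (0.2322 M⁻¹ min⁻¹)

The scheme holds no step from product back; starting material also leaves as homo dimer, with 0.232 M⁻¹ min⁻¹. Sunday's product share stood at 0.526 of its opening share of 0.717. In Monday's run, product came to half of the starting material charged at 7.55 min. Monday's rate where product equals two percent of Tuesday's starting material, 0.037 M min⁻¹, makes the opening share there 0.697, and with Monday's 34 min share as ceiling the join gives 47.0 %.

The numbers in the tables come from a simulation from invented constants.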